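The constants used here are those of an exercise; the flask was simulated.

A constant of 1.74 at 40 °C for the opening of the substrate is the number to start from. The four flasks below carry one charge and differ in their temperature history, and the question is how much open intermediate each holds at the end.

| flask | substrate | partner | capture agent | temperature | time | remark |
|---|---|---|---|---|---|---|
| Tuesday's | 0.020 M | 1.10 equiv | 0.400 mM | 15 °C | 3.0 h |  |
| Thursday's | 0.020 M | 1.10 equiv | 0.400 mM | 65 °C | 3.0 h |  |
| Friday's | 0.020 M | 1.10 equiv | 0.400 mM | 40 °C | 3.0 h |  |
| Sunday's | 0.020 M | 1.10 equiv | 0.400 mM |  | 3.0 h | at 65 °C until 40 min, from then on at 15 °C |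

- which flask leads in amount of open intermediate, in percent of the substrate charged ("all alike" within 1.5 percentage points) (Tuesday's / Thursday's / Friday's / Sunday's / all alike)
- how much open intermediate is there at the end, in percent of the substrate charged: Tuesday's
- how much open intermediate is there at the end, in percent of the substrate charged: Thursday's
- how much open intermediate is there at the end, in percent of the substrate charged: Friday's
- how much open intermediate is there at the end, in percent of the substrate charged: Sunday's

    substrate ⇌ open intermediate (K1 = 1.74, k1 = 1.04 h⁻¹, Ea1 = 98.0 kJ mol⁻¹, ΔH1 = −28.0 kJ mol⁻¹)
    partner → second intermediate (k2 = 0.178 h⁻¹, Ea2 = 110 kJ mol⁻¹)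
    open intermediate + second intermediate ⇌ product (K3 = 122 M⁻¹, k3 = 10.0 M⁻¹ h⁻¹, Ea3 = 53.0 kJ mol⁻¹, ΔH3 = −57.0 kJ mol⁻¹)
    second intermediate + capture agent → trapped intermediate (k4 = 13.1 M⁻¹ h⁻¹, Ea4 = 61.0 kJ mol⁻¹)
    second intermediate → decomposed reagent (k5 = 0.147 h⁻¹, Ea5 = 101 kJ mol⁻¹)
    (constants at 40 °C)

- the constants hold at 40 °C; other temperatures follow from the activation energies and enthalpies

That constant gives 63.5% at 40 °C, and this is the balance share: K over one plus K, the part of substrate and open intermediate together that stands open once the opening has balanced at the flask's temperature. The enthalpy moves the constant to 4.42 at 15 °C and 0.786 at 65 °C, while the activation energy moves the forward constant to 0.0397 h⁻¹ and 16.8 h⁻¹.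

Two extreme flasks, both without partner, can be solved in the head. In the slow one nothing returns, and open intermediate grows as forward constant times time; in the fast one it stands at the balance share. Tuesday's lies near the slow one, kinetic control, with 11.9% against a balance share of 81.6%. One line joins the extremes, with B the balance share and k the forward constant:

open share = B · (1 − exp(−k·t/B))

This gives 11.1% for Tuesday's and 44.0% for Thursday's, whose relaxation time of 1.57 min is far shorter than the time. For Friday's the line gives 63.0% before the drain to product.

That drain is the small correction. Let second intermediate pile up at the partner's starting rate with none lost, let open intermediate stand at its balance share, and let product never return. Product then reaches 11.2% of the substrate, which lowers Friday's open intermediate to 56.0%. The scheme also lets second intermediate decompose and product return, and both lessen that drain, so the reckoning places Friday's between the two versions and commits to the midpoint, 59.5%.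

Sunday's spends 40 min hot, long against that relaxation time, so the reckoning lets it enter the cold at the hot balance share and creep toward 81.6% at the cold rate k/B, which gives 48.0% before any correction for product. The reckoning therefore ranks Friday's first.

The forecast names Friday's too, with 11.1% for Tuesday's, 43.8% for Thursday's, 58.5% for Friday's and 44.8% for Sunday's, on the ground that “Friday's reaches a favourable equilibrium with only a small drain to product”. Its Sunday's figure lies lower than the reckoning's.

The flasks give 11.1% for Tuesday's, 43.8% for Thursday's, 58.7% for Friday's and 44.3% for Sunday's, with Friday's ahead.

Friday's ended with 5.91% as product, and the balance share of what remains comes to 59.7% of the substrate charged, beside the 58.7% it held. The neighbour of Friday's charged with 2.80 equiv of partner takes the same reckoning: its 14.2% of product leaves 54.5% as the balance share of the remainder, and that neighbour held 52.5% of open intermediate at the end.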